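**Plan**

1. Atoms are numbered as in prostanoic acid (C1 acid carbon, ring C8–C12, carbinols C9 and C11, methylene C10, lower chain C13–C20). The retrosynthesis cuts C13=C14 (Horner–Wadsworth–Emmons), C6=C7 (Wittig, later hydrogenated) and, in one operation, the two ring bonds C8–C9 and C10–C11.
2. The feature used is that C10 is a CH2 between C9 and the carbinol C11, and that C8 bears the one-carbon branch C7. With C7 and C11 as formyl groups, C7–C8–C12–C11 is a 2-substituted succinaldehyde (enamine carbon C8, electrophilic C11), and C9=C10 is a nitroalkene (electrophilic C9, nitronate carbon C10).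
3. Forward: dialdehyde 4 and silyl nitroethylene 6 give the only ring in step 5 (Michael/Henry, with the C7 formyl group reduced in the same flask). Fluoride then removes SiMe3 and NO2 together as the C9=C10 alkene, and a silicon tether on O7 delivers the 9-hydroxyl. C7 is re-oxidised and extended by Wittig (C1–C6), and C13 by Horner–Wadsworth–Emmons (C14–C20).
4. Stereochemistry: the amine catalyst fixes only C9 (silicon-bearing, not epimerisable). C8, C12 and C11 are relayed from it by equilibration to the all-trans ring, which also makes the racemic dialdehyde converge. The 9-hydroxyl is relayed from C8 through the tether, C15 comes from a Corey–Bakshi–Shibata reduction, and C19 is bought as (R)-butane-1,3-diol.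

Key step: step 5

Assumption: 1 is the commercial mixture of acetal diastereomers and 4 is used as the racemate, since its stereocentre is alpha to a formyl group and epimerises in step 5; "alpha face" means the ring face that carries the C8 chain in the target.

**Route**

Step 1
Reactants: 1 2,5-dimethoxytetrahydrofuran-3-carbaldehyde
Product: 2 (2,5-dimethoxytetrahydrofuran-3-yl)methanol
Conditions: NaBH4, MeOH, 0 °C
Reagents that add atoms: none
Why: Borohydride reduction of the aldehyde to the primary alcohol (the later C13 oxygen), which leaves both acetal carbons untouched and sets no stereocentre that survives.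

Step 2
Reactants: 2 (2,5-dimethoxytetrahydrofuran-3-yl)methanol
Product: 3 3-[(benzyloxy)methyl]-2,5-dimethoxytetrahydrofuran
Conditions: NaH, BnBr, Bu4NI (cat.), THF, 0 °C → rt
Reagents that add atoms: benzyl bromide, BrCc1ccccc1
Why: Williamson ether synthesis; the benzyl ether should survive steps 3 to 10 and fall together with the side-chain alkene in the hydrogenation of step 11.

Step 3
Reactants: 3 3-[(benzyloxy)methyl]-2,5-dimethoxytetrahydrofuran
Product: 4 2-[(benzyloxy)methyl]butanedial (racemic)
Conditions: 0.1 M aq. HCl, THF, 50 °C; extraction into CH2Cl2; used at once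
Reagents that add atoms: water, O
Why: Acid-catalysed hydrolysis of the cyclic bis-acetal frees the 1,4-dialdehyde in the way succinaldehyde itself is freed from 2,5-dimethoxytetrahydrofuran, and its stereocentre, alpha to a formyl group, is deliberately left racemic.

Step 4
Reactants: 5 (E)-1,2-bis(trimethylsilyl)ethene
Product: 6 (E)-trimethyl(2-nitroethenyl)silane
Conditions: NO2BF4 (1.0 equiv), MeCN, −35 → 0 °C
Reagents that add atoms: nitronium tetrafluoroborate, O=[N+]=O.F[B-](F)(F)F
Why: Electrophilic ipso-nitrodesilylation of a vinylsilane through a beta-silyl-stabilised cation, which should keep the E geometry and stop after one substitution because the nitroalkene formed is deactivated.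

Step 5
Reactants: 4 2-[(benzyloxy)methyl]butanedial; 6 (E)-trimethyl(2-nitroethenyl)silane
Product: 9 (1S,2S,3S,4S,5S)-2-[(benzyloxy)methyl]-3-(hydroxymethyl)-5-nitro-4-(trimethylsilyl)cyclopentan-1-ol, via Michael adduct 7 (not isolated), via cyclopentanecarbaldehyde 8 (not isolated)
Conditions: 4 (1.5 equiv), (R)-2-[diphenyl(trimethylsilyloxy)methyl]pyrrolidine (10 mol%), 4-nitrophenol (10 mol%), MeCN, 0 °C → rt; then iPr2NEt (1 equiv), rt, until the isomer ratio no longer changes; then NaBH4, MeOH, 0 °C
Reagents that add atoms: none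
Why: The amine condenses with the unbranched formyl group of 4, and the enamine carbon C8 adds to the silicon-bearing beta-carbon C9 of 6 through the acyclic synclinal transition state usual for this catalyst class, in which the diphenyl(silyloxy)methyl group blocks one enamine face, so that C9 should form with S configuration. iPr2NEt then turns the nitro group of 7 into its nitronate, whose carbon C10 adds to the C11 formyl group, so the cyclopentane C8–C9–C10–C11–C12 closes by a 5-exo-trig Henry (nitro-aldol) addition. The closest known reaction type is the diarylprolinol silyl ether catalysed Michael/Henry [3+2] annulation of succinaldehyde with nitroalkenes. C9 is the only centre the catalyst fixes and it cannot epimerise, whereas C8 (alpha to CHO), C10 (alpha to NO2) and C12 (alpha to the C11 formyl group until the ring closes) epimerise under the amine base and the Henry addition that creates C11 is reversible; both C12 epimers of 4 and all ring isomers should therefore drain into the all-trans aldehyde 8 (CHO trans to SiMe3, CH2OBn trans to CHO, OH trans to CH2OBn), which has the C8, C11 and C12 configurations of the target. The step needs enamine formation at one of two formyl groups and attack at a hindered beta-carbon: the alpha-branch at C12 keeps the amine off the C11 formyl group, and the nitro group polarises 6 so that only its silicon-bearing carbon is electrophilic. The borohydride quench reduces the C7 formyl group of 8 (and surplus 4), which freezes C8 and provides the O7 handle used in steps 7 and 9.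

Step 6
Reactants: 9 (1S,2S,3S,4S,5S)-2-[(benzyloxy)methyl]-3-(hydroxymethyl)-5-nitro-4-(trimethylsilyl)cyclopentan-1-ol
Product: 10 (1R,4S,5S)-5-[(benzyloxy)methyl]-4-(hydroxymethyl)cyclopent-2-en-1-ol
Conditions: Bu4NF (3 equiv), THF, 0 °C → rt
Reagents that add atoms: none
Why: Proposed new method: fluoride attack on silicon turns the C9–Si bond into a carbanion equivalent that expels nitrite from the neighbouring C10 in an anti, E1cB-like 1,2-elimination (SiMe3 and NO2 are trans in 9, and C10 can equilibrate through its nitronate), so the alkene can only form between the two carbons that carried the helper groups; the closest known reaction types are the fluoride-induced elimination of beta-silyl sulfones to alkenes and the Peterson olefination, with nitrite as leaving group as in eliminations of beta-nitro sulfones.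

Step 7
Reactants: 10 (1R,4S,5S)-5-[(benzyloxy)methyl]-4-(hydroxymethyl)cyclopent-2-en-1-ol
Product: 13 (1S,3R,4S,5S)-4-[(benzyloxy)methyl]-5-(hydroxymethyl)cyclopentane-1,3-diol, via bis(dimethylsilyl) ether 11 (not isolated), via oxasilolane 12 (not isolated)
Conditions: (HMe2Si)2NH, neat, rt, then evaporation; Pt2[(CH2=CHSiMe2)2O]3 (zerovalent platinum, 0.5 mol%), hexane, rt → 50 °C; then 30% H2O2, KF, KHCO3, THF/MeOH, rt
Reagents that add atoms: 1,1,3,3-tetramethyldisilazane, C[SiH](C)N[SiH](C)C; hydrogen peroxide, OO
Why: Intramolecular hydrosilylation of a homoallylic silyl ether (5-exo) followed by Tamao oxidation: the Si–H bond tethered to O7 can reach only the near alkene carbon C9 and only from the face of the C8–C7 bond, which gives a cis-fused oxasilolane, and the oxidation replaces C–Si by C–OH with retention, so the new C9 hydroxyl should be cis to the C8 side arm and to the C11 hydroxyl.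

Step 8
Reactants: 13 (1S,3R,4S,5S)-4-[(benzyloxy)methyl]-5-(hydroxymethyl)cyclopentane-1,3-diol
Product: 14 tris(triethylsilyl) ether of 13
Conditions: Et3SiOTf (3.5 equiv), 2,6-lutidine, CH2Cl2, −78 → 0 °C
Reagents that add atoms: triethylsilyl trifluoromethanesulfonate, CC[Si](CC)(CC)OS(=O)(=O)C(F)(F)F
Why: Silylation of all three hydroxyl groups; triethylsilyl is chosen because its primary ether can be oxidised directly in step 9 while its secondary ethers should last until the final acid treatment.

Step 9
Reactants: 14 tris(triethylsilyl) ether of 13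
Product: 15 (1R,2S,3R,5S)-2-[(benzyloxy)methyl]-3,5-bis[(triethylsilyl)oxy]cyclopentane-1-carbaldehyde
Conditions: (COCl)2, DMSO, CH2Cl2, −78 → −30 °C; then Et3N, −78 → 0 °C; crude aldehyde used at once
Reagents that add atoms: none
Why: Swern oxidation in which the activated sulfoxide cleaves the unhindered primary triethylsilyl ether and oxidises it directly to the aldehyde while the two secondary silyl ethers stay, and the cold, short exposure to Et3N should keep the C8 stereocentre alpha to the new formyl group intact.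

Step 10
Reactants: 15 (1R,2S,3R,5S)-2-[(benzyloxy)methyl]-3,5-bis[(triethylsilyl)oxy]cyclopentane-1-carbaldehyde; 16 (5-carboxypentyl)triphenylphosphonium bromide
Product: 18 methyl (6Z)-7-[(1R,2S,3R,5S)-2-[(benzyloxy)methyl]-3,5-bis[(triethylsilyl)oxy]cyclopentyl]hept-6-enoate, via carboxylic acid 17 (not isolated)
Conditions: 16 (2.5 equiv), KN(SiMe3)2 (5 equiv), THF, −78 → 0 °C; aq. NH4Cl; then Me3SiCHN2, MeOH/toluene, 0 °C
Reagents that add atoms: trimethylsilyldiazomethane, C[Si](C)(C)C=[N+]=[N-]
Why: Wittig olefination with a non-stabilised ylide (Z-selective, although the geometry does not matter because step 11 saturates the alkene) joins C7 to the C1–C6 chain and the acid is esterified in the same flask; the low-temperature conditions should neither epimerise C8 nor eliminate the beta-silyloxy group.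

Step 11
Reactants: 18 methyl (6Z)-7-[(1R,2S,3R,5S)-2-[(benzyloxy)methyl]-3,5-bis[(triethylsilyl)oxy]cyclopentyl]hept-6-enoate
Product: 19 methyl 7-[(1R,2S,3R,5S)-2-(hydroxymethyl)-3,5-bis[(triethylsilyl)oxy]cyclopentyl]heptanoate
Conditions: H2 (1 atm), Pd on carbon (10 wt% Pd), EtOAc, rt
Reagents that add atoms: none
Why: Heterogeneous hydrogenation saturates the C6=C7 alkene and hydrogenolyses the benzyl ether in one operation, while the silyl ethers and the ester should survive in a non-protic solvent.

Step 12
Reactants: 20 (3R)-butane-1,3-diol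
Product: 21 (2R)-4-iodobutan-2-ol
Conditions: PPh3, I2, imidazole, CH2Cl2, 0 °C
Reagents that add atoms: iodine, II
Why: Appel-type iodination, selective for the primary hydroxyl, leaves the bought stereocentre (the later C19) untouched.

Step 13
Reactants: 21 (2R)-4-iodobutan-2-ol
Product: 22 triethyl{[(2R)-4-iodobutan-2-yl]oxy}silane
Conditions: Et3SiCl, imidazole, CH2Cl2, 0 °C → rt
Reagents that add atoms: chlorotriethylsilane, CC[Si](Cl)(CC)CC
Why: Standard silylation of the secondary hydroxyl, which does not touch the stereocentre.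

Step 14
Reactants: 22 triethyl{[(2R)-4-iodobutan-2-yl]oxy}silane; 23 dimethyl (2-oxopropyl)phosphonate
Product: 24 dimethyl [(6R)-2-oxo-6-[(triethylsilyl)oxy]heptyl]phosphonate
Conditions: 23, NaH, THF, 0 °C; n-BuLi, 0 °C; then 22, 0 °C → rt; aq. NH4Cl
Reagents that add atoms: none
Why: Alkylation of the 1,3-dianion of a beta-ketophosphonate, which should react with the primary iodide at its more basic terminal (methyl-derived) carbon in an SN2 displacement.

Step 15
Reactants: 19 methyl 7-[(1R,2S,3R,5S)-2-(hydroxymethyl)-3,5-bis[(triethylsilyl)oxy]cyclopentyl]heptanoate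
Product: 25 methyl 7-[(1R,2R,3R,5S)-2-formyl-3,5-bis[(triethylsilyl)oxy]cyclopentyl]heptanoate
Conditions: Dess–Martin periodinane, NaHCO3, CH2Cl2, 0 °C → rt
Reagents that add atoms: none
Why: Dess–Martin oxidation of the primary alcohol under buffered, non-basic conditions, so that the beta-silyloxy aldehyde should neither eliminate nor epimerise at C12, which already holds the more stable trans,trans arrangement.

Step 16
Reactants: 25 methyl 7-[(1R,2R,3R,5S)-2-formyl-3,5-bis[(triethylsilyl)oxy]cyclopentyl]heptanoate; 24 dimethyl [(6R)-2-oxo-6-[(triethylsilyl)oxy]heptyl]phosphonate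
Product: 26 methyl 7-[(1R,2R,3R,5S)-2-[(1E,7R)-3-oxo-7-[(triethylsilyl)oxy]oct-1-en-1-yl]-3,5-bis[(triethylsilyl)oxy]cyclopentyl]heptanoate
Conditions: LiCl, iPr2NEt, MeCN, rt
Reagents that add atoms: none
Why: Horner–Wadsworth–Emmons olefination with a stabilised phosphonate under mild amine/LiCl conditions should give the E-enone without beta-elimination of the C11 silyloxy group.

Step 17
Reactants: 26 methyl 7-[(1R,2R,3R,5S)-2-[(1E,7R)-3-oxo-7-[(triethylsilyl)oxy]oct-1-en-1-yl]-3,5-bis[(triethylsilyl)oxy]cyclopentyl]heptanoate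
Product: 27 methyl 7-[(1R,2R,3R,5S)-2-[(1E,3S,7R)-3-hydroxy-7-[(triethylsilyl)oxy]oct-1-en-1-yl]-3,5-bis[(triethylsilyl)oxy]cyclopentyl]heptanoate
Conditions: (R)-2-methyl-CBS-oxazaborolidine (20 mol%), catecholborane, toluene, −78 °C
Reagents that add atoms: none
Why: Corey–Bakshi–Shibata reduction, in which the catalyst binds the enone with the alkenyl group as the large substituent and delivers hydride 1,2 to one face, which with the (R)-catalyst should give the 15S allylic alcohol and leave the ester untouched.

Step 18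
Reactants: 27 methyl 7-[(1R,2R,3R,5S)-2-[(1E,3S,7R)-3-hydroxy-7-[(triethylsilyl)oxy]oct-1-en-1-yl]-3,5-bis[(triethylsilyl)oxy]cyclopentyl]heptanoate
Product: 29 7-[(1R,2R,3R,5S)-3,5-dihydroxy-2-[(1E,3S,7R)-3,7-dihydroxyoct-1-en-1-yl]cyclopentyl]heptanoic acid, via lithium carboxylate 28 (not isolated)
Conditions: LiOH, THF/MeOH/H2O, rt; then AcOH/H2O (to pH 3–4), 35 °C
Reagents that add atoms: lithium hydroxide, [Li+].[OH-]
Why: Saponification of the methyl ester followed in the same flask by mild acid hydrolysis of the three triethylsilyl ethers, conditions under which the allylic C15 alcohol and the other stereocentres should not be affected.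

**Compound list**

1 | 2,5-dimethoxytetrahydrofuran-3-carbaldehyde (mixture of diastereomers) | COC1CC(C=O)C(OC)O1 | starting material
2 | (2,5-dimethoxytetrahydrofuran-3-yl)methanol (mixture of diastereomers) | COC1CC(CO)C(OC)O1 | intermediate
3 | 3-[(benzyloxy)methyl]-2,5-dimethoxytetrahydrofuran (mixture of diastereomers) | COC1CC(COCc2ccccc2)C(OC)O1 | intermediate
4 | 2-[(benzyloxy)methyl]butanedial (racemic) | O=CCC(COCc1ccccc1)C=O | intermediate
5 | (E)-1,2-bis(trimethylsilyl)ethene | C[Si](C)(C)/C=C/[Si](C)(C)C | starting material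
6 | (E)-trimethyl(2-nitroethenyl)silane | C[Si](C)(C)/C=C/[N+](=O)[O-] | intermediate
7 | (3R)-2-[(benzyloxy)methyl]-3-[(1S)-2-nitro-1-(trimethylsilyl)ethyl]butanedial (both C2 epimers; formed in the flask) | O=C[C@H]([C@H]([Si](C)(C)C)C[N+](=O)[O-])C(COCc1ccccc1)C=O | intermediate
8 | (1S,2S,3S,4S,5S)-2-[(benzyloxy)methyl]-3-hydroxy-4-nitro-5-(trimethylsilyl)cyclopentane-1-carbaldehyde (formed in the flask) | c1ccccc1COC[C@@H]2[C@@H](C=O)[C@H]([Si](C)(C)C)[C@@H]([N+](=O)[O-])[C@H]2O | intermediate
9 | (1S,2S,3S,4S,5S)-2-[(benzyloxy)methyl]-3-(hydroxymethyl)-5-nitro-4-(trimethylsilyl)cyclopentan-1-ol | c1ccccc1COC[C@@H]2[C@@H](CO)[C@H]([Si](C)(C)C)[C@@H]([N+](=O)[O-])[C@H]2O | intermediate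
10 | (1R,4S,5S)-5-[(benzyloxy)methyl]-4-(hydroxymethyl)cyclopent-2-en-1-ol | c1ccccc1COC[C@@H]2[C@@H](CO)C=C[C@H]2O | intermediate
11 | bis(dimethylsilyl) ether of 10 (formed in the flask) | c1ccccc1COC[C@@H]2[C@@H](CO[SiH](C)C)C=C[C@H]2O[SiH](C)C | intermediate
12 | cis-fused 1-oxa-2-silacyclopentane linking O7 and C9, with O11 as its dimethylsilyl ether (formed in the flask) | c1ccccc1COC[C@@H]2[C@@H](CO[Si]3(C)C)[C@@H]3C[C@H]2O[SiH](C)C | intermediate
13 | (1S,3R,4S,5S)-4-[(benzyloxy)methyl]-5-(hydroxymethyl)cyclopentane-1,3-diol | c1ccccc1COC[C@@H]2[C@@H](CO)[C@@H](O)C[C@H]2O | intermediate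
14 | tris(triethylsilyl) ether of 13 (configuration as in 13) | c1ccccc1COC[C@@H]2[C@@H](CO[Si](CC)(CC)CC)[C@@H](O[Si](CC)(CC)CC)C[C@H]2O[Si](CC)(CC)CC | intermediate
15 | (1R,2S,3R,5S)-2-[(benzyloxy)methyl]-3,5-bis[(triethylsilyl)oxy]cyclopentane-1-carbaldehyde | c1ccccc1COC[C@@H]2[C@@H](C=O)[C@@H](O[Si](CC)(CC)CC)C[C@H]2O[Si](CC)(CC)CC | intermediate
16 | (5-carboxypentyl)triphenylphosphonium bromide | OC(=O)CCCCC[P+](c1ccccc1)(c1ccccc1)c1ccccc1.[Br-] | starting material
17 | (6Z)-7-[(1R,2S,3R,5S)-2-[(benzyloxy)methyl]-3,5-bis[(triethylsilyl)oxy]cyclopentyl]hept-6-enoic acid (formed in the flask) | c1ccccc1COC[C@@H]2[C@@H](/C=C\CCCCC(=O)O)[C@@H](O[Si](CC)(CC)CC)C[C@H]2O[Si](CC)(CC)CC | intermediate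
18 | methyl (6Z)-7-[(1R,2S,3R,5S)-2-[(benzyloxy)methyl]-3,5-bis[(triethylsilyl)oxy]cyclopentyl]hept-6-enoate | c1ccccc1COC[C@@H]2[C@@H](/C=C\CCCCC(=O)OC)[C@@H](O[Si](CC)(CC)CC)C[C@H]2O[Si](CC)(CC)CC | intermediate
19 | methyl 7-[(1R,2S,3R,5S)-2-(hydroxymethyl)-3,5-bis[(triethylsilyl)oxy]cyclopentyl]heptanoate | OC[C@@H]1[C@@H](CCCCCCC(=O)OC)[C@@H](O[Si](CC)(CC)CC)C[C@H]1O[Si](CC)(CC)CC | intermediate
20 | (3R)-butane-1,3-diol | C[C@@H](O)CCO | starting material
21 | (2R)-4-iodobutan-2-ol | C[C@@H](O)CCI | intermediate
22 | triethyl{[(2R)-4-iodobutan-2-yl]oxy}silane | ICC[C@@H](C)O[Si](CC)(CC)CC | intermediate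
23 | dimethyl (2-oxopropyl)phosphonate | COP(=O)(OC)CC(C)=O | starting material
24 | dimethyl [(6R)-2-oxo-6-[(triethylsilyl)oxy]heptyl]phosphonate | COP(=O)(OC)CC(=O)CCC[C@@H](C)O[Si](CC)(CC)CC | intermediate
25 | methyl 7-[(1R,2R,3R,5S)-2-formyl-3,5-bis[(triethylsilyl)oxy]cyclopentyl]heptanoate | O=C[C@@H]1[C@@H](CCCCCCC(=O)OC)[C@@H](O[Si](CC)(CC)CC)C[C@H]1O[Si](CC)(CC)CC | intermediate
26 | methyl 7-[(1R,2R,3R,5S)-2-[(1E,7R)-3-oxo-7-[(triethylsilyl)oxy]oct-1-en-1-yl]-3,5-bis[(triethylsilyl)oxy]cyclopentyl]heptanoate | C[C@@H](O[Si](CC)(CC)CC)CCCC(=O)/C=C/[C@@H]1[C@@H](CCCCCCC(=O)OC)[C@@H](O[Si](CC)(CC)CC)C[C@H]1O[Si](CC)(CC)CC | intermediate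
27 | methyl 7-[(1R,2R,3R,5S)-2-[(1E,3S,7R)-3-hydroxy-7-[(triethylsilyl)oxy]oct-1-en-1-yl]-3,5-bis[(triethylsilyl)oxy]cyclopentyl]heptanoate | C[C@@H](O[Si](CC)(CC)CC)CCC[C@H](O)/C=C/[C@@H]1[C@@H](CCCCCCC(=O)OC)[C@@H](O[Si](CC)(CC)CC)C[C@H]1O[Si](CC)(CC)CC | intermediate
28 | lithium carboxylate of 27 (formed in the flask) | [Li+].C[C@@H](O[Si](CC)(CC)CC)CCC[C@H](O)/C=C/[C@@H]1[C@@H](CCCCCCC(=O)[O-])[C@@H](O[Si](CC)(CC)CC)C[C@H]1O[Si](CC)(CC)CC | intermediate
29 | 7-[(1R,2R,3R,5S)-3,5-dihydroxy-2-[(1E,3S,7R)-3,7-dihydroxyoct-1-en-1-yl]cyclopentyl]heptanoic acid | C[C@@H](O)CCC[C@H](O)/C=C/[C@@H]1[C@@H](CCCCCCC(=O)O)[C@@H](O)C[C@H]1O | target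

**Step count**

Total steps: 18. Longest linear sequence: 14 steps (1, 2, 3, 5, 6, 7, 8, 9, 10, 11, 15, 16, 17, 18).

**Steps most likely to fail**

Step 6 (Proposed new method). What may go wrong: fluoride may only cause protodesilylation without loss of nitrite, or the basic fluoride may open the ring by retro-Henry cleavage before the elimination occurs. The fallback uses known reactions only, sets out from 9 and comes back at 10. The secondary nitro group is converted into the ketone by a Nef-type reaction (NaNO2, AcOH, DMSO, 35 °C), giving the alpha-silyl ketone (2S,3S,4S,5S)-3-[(benzyloxy)methyl]-2-hydroxy-4-(hydroxymethyl)-5-(trimethylsilyl)cyclopentan-1-one F1. NaBH4 (MeOH, −40 °C) reduces it to the beta-hydroxysilane 3-[(benzyloxy)methyl]-4-(hydroxymethyl)-5-(trimethylsilyl)cyclopentane-1,2-diol F2 (either epimer at the new carbinol). Peterson elimination (KH in THF for the epimer with OH syn to silicon, BF3·OEt2 in CH2Cl2 for the anti epimer) should then give 10.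

Step 5. What may go wrong: poor facial selectivity in the Michael addition to the hindered silyl nitroalkene, so that 9 and everything after it is enantiomerically impure. The fallback adds an enzymatic kinetic resolution, sets out from 10 and comes back at 10. A lipase (a serine hydrolase, for example that of Burkholderia cepacia) with vinyl acetate in tert-butyl methyl ether should acylate the primary hydroxyl of both enantiomers. By the empirical rule for secondary alcohols (large substituent the sp3 carbon C12, smaller one the vinylic C10), it should acylate the secondary allylic hydroxyl only of the wanted 1R enantiomer. This gives the diacetate of 10, F3, and leaves the unwanted enantiomer as the primary monoacetate of ent-10, F4. After separation, methanolysis of F3 (K2CO3, MeOH) returns 10.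

Step 9. What may go wrong: the secondary silyl ethers may be cleaved as well, or the aldehyde may epimerise at C8 or lose the beta-silyloxy group during the amine quench. The fallback replaces the oxidation/olefination by a displacement at C7, sets out from 13 and comes back at 19. Appel iodination of the primary hydroxyl (PPh3, I2, imidazole) gives (1S,3R,4S,5R)-4-[(benzyloxy)methyl]-5-(iodomethyl)cyclopentane-1,3-diol F5. Et3SiOTf with 2,6-lutidine gives its bis(triethylsilyl) ether F6. A Negishi alkyl–alkyl coupling (NiCl2·glyme with a pybox ligand, or Pd2(dba)3 with tricyclopentylphosphine and N-methylimidazole) with (6-methoxy-6-oxohexyl)zinc bromide F7, made from methyl 6-bromohexanoate and zinc, gives methyl 7-[(1R,2S,3R,5S)-2-[(benzyloxy)methyl]-3,5-bis[(triethylsilyl)oxy]cyclopentyl]heptanoate F8. Hydrogenolysis of its benzyl ether under the conditions of step 11 gives 19.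

**Further compounds**

F1 | step 6 | (2S,3S,4S,5S)-3-[(benzyloxy)methyl]-2-hydroxy-4-(hydroxymethyl)-5-(trimethylsilyl)cyclopentan-1-one | c1ccccc1COC[C@@H]2[C@@H](CO)[C@H]([Si](C)(C)C)C(=O)[C@H]2O
F2 | step 6 | (2S,3S,4S,5S)-3-[(benzyloxy)methyl]-4-(hydroxymethyl)-5-(trimethylsilyl)cyclopentane-1,2-diol (either C1 epimer) | c1ccccc1COC[C@@H]2[C@@H](CO)[C@H]([Si](C)(C)C)C(O)[C@H]2O
F3 | step 5 | diacetate of 10 | c1ccccc1COC[C@@H]2[C@@H](COC(C)=O)C=C[C@H]2OC(C)=O
F4 | step 5 | primary monoacetate of ent-10 | c1ccccc1COC[C@H]2[C@H](COC(C)=O)C=C[C@@H]2O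
F5 | step 9 | (1S,3R,4S,5R)-4-[(benzyloxy)methyl]-5-(iodomethyl)cyclopentane-1,3-diol | c1ccccc1COC[C@@H]2[C@@H](CI)[C@@H](O)C[C@H]2O
F6 | step 9 | bis(triethylsilyl) ether of F5 | c1ccccc1COC[C@@H]2[C@@H](CI)[C@@H](O[Si](CC)(CC)CC)C[C@H]2O[Si](CC)(CC)CC
F7 | step 9 | (6-methoxy-6-oxohexyl)zinc bromide | COC(=O)CCCCC[Zn]Br
F8 | step 9 | methyl 7-[(1R,2S,3R,5S)-2-[(benzyloxy)methyl]-3,5-bis[(triethylsilyl)oxy]cyclopentyl]heptanoate | c1ccccc1COC[C@@H]2[C@@H](CCCCCCC(=O)OC)[C@@H](O[Si](CC)(CC)CC)C[C@H]2O[Si](CC)(CC)CC
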